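## Retrosynthetic overview

1. Last bond: the exocyclic C–N amidine bond between the 2-aminoimidazole and C4 of 1-methylparabanic acid, which is made separately from N-methylurea and oxalyl chloride and activated as its O-silyl imidate.
2. The 2-aminoimidazole ring comes from an N-methyl α-amino ketone and cyanamide; the N-methylamine carbon becomes C5 and the ketone carbon C4.
3. Key C–C bond (the future C4–CH2Ar bond): crossed Claisen condensation of the imidazolide of an N-Boc-N-methyl arylalanine with the lithium enolate of tert-butyl 4-methoxyphenylacetate, followed by acidolysis and decarboxylation.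
4. The arylalanine comes from benzylation of the Boc-sarcosine methyl ester enolate with O-benzylisovanillyl bromide (from isovanillin); the phenol stays benzyl-protected until the imidazole exists.
5. Ring order: parabanic acid ring (side branch), then the imidazole ring, then the two heterocycles are joined.

Assumption: the target has no stereogenic element, so it is made as the single achiral compound shown; stereocentres in intermediates are left racemic because they are later flattened or excised.

## Route

Step 1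
Reactants: 1 isovanillin (3-hydroxy-4-methoxybenzaldehyde)
Product: 2 3-(benzyloxy)-4-methoxybenzaldehyde
Conditions: BnBr (1.1 equiv), K2CO3 (1.5 equiv), DMF, rt, 12 h
Reagents that add atoms: benzyl bromide, BrCc1ccccc1
Why: Williamson ether synthesis; the phenoxide is the only nucleophile and benzyl bromide is an excellent SN2 electrophile.

Step 2
Reactants: 2 3-(benzyloxy)-4-methoxybenzaldehyde
Product: 3 [3-(benzyloxy)-4-methoxyphenyl]methanol
Conditions: NaBH4 (1.0 equiv), MeOH/THF, 0 °C to rt; water quench
Reagents that add atoms: none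
Why: Borohydride reduction of an aryl aldehyde to the primary alcohol; both ethers are inert and no stereocentre is formed.

Step 3
Reactants: 3 [3-(benzyloxy)-4-methoxyphenyl]methanol
Product: 4 2-(benzyloxy)-4-(bromomethyl)-1-methoxybenzene
Conditions: PBr3 (0.4 equiv), CH2Cl2, 0 °C, 1 h; used directly
Reagents that add atoms: phosphorus tribromide, BrP(Br)Br
Why: Alcohol-to-bromide substitution with PBr3 (O-activation, then bromide displacement) is fast for an electron-rich benzylic alcohol and leaves the aryl ethers untouched at 0 °C.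

Step 4
Reactants: 4 2-(benzyloxy)-4-(bromomethyl)-1-methoxybenzene; 5 methyl N-(tert-butoxycarbonyl)-N-methylglycinate (Boc-Sar-OMe)
Product: 7 methyl 3-[3-(benzyloxy)-4-methoxyphenyl]-2-[(tert-butoxycarbonyl)(methyl)amino]propanoate (racemic), via lithium enolate 6 (not isolated)
Conditions: 5 (1.2 equiv), LiN(SiMe3)2 (1.25 equiv), THF, −78 °C, 45 min; then 4, −78 → −20 °C, 3 h; aq NH4Cl
Reagents that add atoms: lithium bis(trimethylsilyl)amide, [Li+].C[Si](C)(C)[N-][Si](C)(C)C (supplies only the lithium of enolate 6; nothing of it remains in 7)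
Why: Ester enolate alkylation (SN2) of the NH-free sarcosinate with a reactive benzylic bromide; the new stereocentre is formed racemic on purpose because it becomes the sp2 C5 of the imidazole.

Step 5
Reactants: 7 methyl 3-[3-(benzyloxy)-4-methoxyphenyl]-2-[(tert-butoxycarbonyl)(methyl)amino]propanoate
Product: 8 3-[3-(benzyloxy)-4-methoxyphenyl]-2-[(tert-butoxycarbonyl)(methyl)amino]propanoic acid (racemic)
Conditions: LiOH·H2O (3 equiv), THF/MeOH/H2O 3:1:1, rt, 6 h; then 1 M HCl to pH 3 at 0 °C
Reagents that add atoms: lithium hydroxide (hydroxide oxygen of the new CO2H), [Li+].[OH-]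
Why: Saponification of a methyl ester; the Boc carbamate and benzyl ether are stable to aqueous LiOH and to a brief cold acidification.

Step 6
Reactants: 9 2-(4-methoxyphenyl)acetic acid
Product: 10 tert-butyl 2-(4-methoxyphenyl)acetate
Conditions: tert-butyl 2,2,2-trichloroacetimidate (2 equiv), BF3·OEt2 (5 mol %), CH2Cl2/cyclohexane, rt, 16 h
Reagents that add atoms: tert-butyl 2,2,2-trichloroacetimidate, CC(C)(C)OC(=N)C(Cl)(Cl)Cl
Why: Acid-catalysed O-tert-butylation of a carboxylic acid by the trichloroacetimidate (SN1-type tert-butyl transfer) gives the hindered ester that resists self-condensation in the next step.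

Step 7
Reactants: 8 3-[3-(benzyloxy)-4-methoxyphenyl]-2-[(tert-butoxycarbonyl)(methyl)amino]propanoic acid; 10 tert-butyl 2-(4-methoxyphenyl)acetate
Product: 13 tert-butyl 5-[3-(benzyloxy)-4-methoxyphenyl]-4-[(tert-butoxycarbonyl)(methyl)amino]-2-(4-methoxyphenyl)-3-oxopentanoate (mixture of racemic diastereomers), via acyl imidazolide 11 (not isolated), via lithium enolate 12 (not isolated)
Conditions: 8, CDI (1.1 equiv), THF, rt, 1 h; separately 10 (3.5 equiv), LiN(SiMe3)2 (3.5 equiv), THF, −78 °C, 45 min; imidazolide solution added at −78 °C, then to −20 °C, 2 h; aq NH4Cl; excess 10 recovered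
Reagents that add atoms: 1,1'-carbonyldiimidazole, O=C(n1ccnc1)n1ccnc1 (supplies only the imidazolyl group of 11; not retained in 13); lithium bis(trimethylsilyl)amide, [Li+].C[Si](C)(C)[N-][Si](C)(C)C (supplies only the lithium of 12; not retained in 13)
Why: Crossed Claisen condensation: the acyl imidazolide is acylating but NH-free, and the tert-butyl arylacetate enolate is used in excess to absorb the liberated imidazole N–H and to deprotonate the acidic β-keto ester product, which drives the reaction. Both new stereocentres are uncontrolled and are later destroyed.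

Step 8
Reactants: 13 tert-butyl 5-[3-(benzyloxy)-4-methoxyphenyl]-4-[(tert-butoxycarbonyl)(methyl)amino]-2-(4-methoxyphenyl)-3-oxopentanoate
Product: 15 4-[3-(benzyloxy)-4-methoxyphenyl]-1-(4-methoxyphenyl)-3-(methylamino)butan-2-one trifluoroacetate salt (racemic), via beta-keto acid salt 14 (not isolated)
Conditions: TFA/CH2Cl2 1:2, 0 °C to rt, 3 h; concentrate; toluene, 50 °C, 1 h
Reagents that add atoms: trifluoroacetic acid (counter-ion of the salt), OC(=O)C(F)(F)F
Why: Acidolysis removes the Boc group and the tert-butyl ester together, and the resulting α-aryl β-keto acid decarboxylates readily. The amine is kept protonated so the α-amino ketone cannot self-condense, and the benzyl aryl ether survives short exposure to TFA at room temperature.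

Step 9
Reactants: 15 4-[3-(benzyloxy)-4-methoxyphenyl]-1-(4-methoxyphenyl)-3-(methylamino)butan-2-one trifluoroacetate salt
Product: 17 5-{[3-(benzyloxy)-4-methoxyphenyl]methyl}-4-[(4-methoxyphenyl)methyl]-1-methyl-1H-imidazol-2-amine, via ketoguanidine 16 (not isolated)
Conditions: H2NCN (4 equiv), EtOH/H2O 1:1, pH 4.5 (1 M NaOH), 95 °C, 3 h; then aq Na2CO3 to pH 10, extraction
Reagents that add atoms: cyanamide, NC#N
Why: Cyanamide/α-amino ketone 2-aminoimidazole synthesis: the secondary amine adds to cyanamide to give the guanidine, which cyclises onto the ketone and dehydrates to the aromatic ring. Because the methyl-bearing nitrogen becomes N1, the regiochemistry (C5 benzyloxy-methoxybenzyl, C4 methoxybenzyl) is fixed, and the last stereocentre becomes sp2.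

Step 10
Reactants: 17 5-{[3-(benzyloxy)-4-methoxyphenyl]methyl}-4-[(4-methoxyphenyl)methyl]-1-methyl-1H-imidazol-2-amine
Product: 18 5-({2-amino-4-[(4-methoxyphenyl)methyl]-1-methyl-1H-imidazol-5-yl}methyl)-2-methoxyphenol
Conditions: H2 (1 atm), 10% Pd/C, MeOH, rt, 6 h
Reagents that add atoms: none
Why: Catalytic hydrogenolysis cleaves only the O-benzyl ether; the methyl ethers, the aromatic imidazole and the amino group are not reduced.

Step 11
Reactants: 19 N-methylurea
Product: 20 1-methylimidazolidine-2,4,5-trione (1-methylparabanic acid)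
Conditions: (COCl)2 (1.1 equiv), THF, 0 °C, then reflux 2 h; recrystallisation
Reagents that add atoms: oxalyl chloride, O=C(Cl)C(=O)Cl
Why: Double N-acylation (cyclocondensation) of the urea with the bis-electrophile oxalyl chloride closes the five-membered trione ring.

Step 12
Reactants: 18 5-({2-amino-4-[(4-methoxyphenyl)methyl]-1-methyl-1H-imidazol-5-yl}methyl)-2-methoxyphenol; 20 1-methylimidazolidine-2,4,5-trione
Product: 22 naamidine B, via silyl imidate 21 (not isolated)
Conditions: 20 (1.5 equiv), BSA (1.6 equiv), MeCN, 80 °C, 1 h, evaporate; then 18, toluene, 110 °C, 16 h; MeOH quench, chromatography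
Reagents that add atoms: N,O-bis(trimethylsilyl)acetamide, CC(=N[Si](C)(C)C)O[Si](C)(C)C (supplies only the Me3Si group of 21; not retained in 22)
Why: Silylation turns the N3–C4 lactam of the parabanic acid into an O-silyl imidate, and the 2-amino group displaces the silyloxy group by addition–elimination to form the amidine at C4 only. The phenol is too weak a nucleophile to compete, and the methanol quench removes all silicon.

## Compound list

1 | isovanillin (3-hydroxy-4-methoxybenzaldehyde) | COc1ccc(C=O)cc1O | starting material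
2 | 3-(benzyloxy)-4-methoxybenzaldehyde | COc1ccc(C=O)cc1OCc1ccccc1 | intermediate
3 | [3-(benzyloxy)-4-methoxyphenyl]methanol | COc1ccc(CO)cc1OCc1ccccc1 | intermediate
4 | 2-(benzyloxy)-4-(bromomethyl)-1-methoxybenzene | COc1ccc(CBr)cc1OCc1ccccc1 | intermediate
5 | methyl N-(tert-butoxycarbonyl)-N-methylglycinate (Boc-Sar-OMe) | COC(=O)CN(C)C(=O)OC(C)(C)C | starting material
6 | lithium enolate of 5 (lithium 1-methoxy-2-[(tert-butoxycarbonyl)(methyl)amino]ethen-1-olate; enolate geometry not controlled and of no consequence) | [Li+].[O-]C(OC)=CN(C)C(=O)OC(C)(C)C | intermediate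
7 | methyl 3-[3-(benzyloxy)-4-methoxyphenyl]-2-[(tert-butoxycarbonyl)(methyl)amino]propanoate (racemic) | COC(=O)C(Cc1ccc(OC)c(OCc2ccccc2)c1)N(C)C(=O)OC(C)(C)C | intermediate
8 | 3-[3-(benzyloxy)-4-methoxyphenyl]-2-[(tert-butoxycarbonyl)(methyl)amino]propanoic acid (racemic) | OC(=O)C(Cc1ccc(OC)c(OCc2ccccc2)c1)N(C)C(=O)OC(C)(C)C | intermediate
9 | 2-(4-methoxyphenyl)acetic acid | COc1ccc(CC(=O)O)cc1 | starting material
10 | tert-butyl 2-(4-methoxyphenyl)acetate | COc1ccc(CC(=O)OC(C)(C)C)cc1 | intermediate
11 | tert-butyl N-{3-[3-(benzyloxy)-4-methoxyphenyl]-1-(1H-imidazol-1-yl)-1-oxopropan-2-yl}-N-methylcarbamate (acyl imidazolide, racemic) | CC(C)(C)OC(=O)N(C)C(Cc1ccc(OC)c(OCc2ccccc2)c1)C(=O)n1ccnc1 | intermediate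
12 | lithium enolate of 10 (lithium 1-tert-butoxy-2-(4-methoxyphenyl)ethen-1-olate; enolate geometry not controlled and of no consequence) | [Li+].[O-]C(OC(C)(C)C)=Cc1ccc(OC)cc1 | intermediate
13 | tert-butyl 5-[3-(benzyloxy)-4-methoxyphenyl]-4-[(tert-butoxycarbonyl)(methyl)amino]-2-(4-methoxyphenyl)-3-oxopentanoate (mixture of racemic diastereomers) | COc1ccc(C(C(=O)OC(C)(C)C)C(=O)C(Cc2ccc(OC)c(OCc3ccccc3)c2)N(C)C(=O)OC(C)(C)C)cc1 | intermediate
14 | 5-[3-(benzyloxy)-4-methoxyphenyl]-2-(4-methoxyphenyl)-4-(methylamino)-3-oxopentanoic acid trifluoroacetate salt (mixture of racemic diastereomers) | CNC(Cc1ccc(OC)c(OCc2ccccc2)c1)C(=O)C(C(=O)O)c1ccc(OC)cc1.OC(=O)C(F)(F)F | intermediate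
15 | 4-[3-(benzyloxy)-4-methoxyphenyl]-1-(4-methoxyphenyl)-3-(methylamino)butan-2-one trifluoroacetate salt (racemic) | CNC(Cc1ccc(OC)c(OCc2ccccc2)c1)C(=O)Cc1ccc(OC)cc1.OC(=O)C(F)(F)F | intermediate
16 | 1-{1-[3-(benzyloxy)-4-methoxyphenyl]-4-(4-methoxyphenyl)-3-oxobutan-2-yl}-1-methylguanidine (racemic) | CN(C(N)=N)C(Cc1ccc(OC)c(OCc2ccccc2)c1)C(=O)Cc1ccc(OC)cc1 | intermediate
17 | 5-{[3-(benzyloxy)-4-methoxyphenyl]methyl}-4-[(4-methoxyphenyl)methyl]-1-methyl-1H-imidazol-2-amine | COc1ccc(Cc2nc(N)n(C)c2Cc2ccc(OC)c(OCc3ccccc3)c2)cc1 | intermediate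
18 | 5-({2-amino-4-[(4-methoxyphenyl)methyl]-1-methyl-1H-imidazol-5-yl}methyl)-2-methoxyphenol | COc1ccc(Cc2nc(N)n(C)c2Cc2ccc(OC)c(O)c2)cc1 | intermediate
19 | N-methylurea | CNC(N)=O | starting material
20 | 1-methylimidazolidine-2,4,5-trione (1-methylparabanic acid) | CN1C(=O)NC(=O)C1=O | intermediate
21 | 1-methyl-4-[(trimethylsilyl)oxy]-1H-imidazole-2,5-dione (silyl imidate) | CN1C(=O)N=C(O[Si](C)(C)C)C1=O | intermediate
22 | naamidine B, 4-({5-[(3-hydroxy-4-methoxyphenyl)methyl]-4-[(4-methoxyphenyl)methyl]-1-methyl-1H-imidazol-2-yl}amino)-1-methyl-1H-imidazole-2,5-dione (achiral) | COc1ccc(Cc2nc(NC3=NC(=O)N(C)C3=O)n(C)c2Cc2ccc(OC)c(O)c2)cc1 | target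

## Summary

Total step count: 12 (steps 6 and 11 are one-step side branches).
Longest linear sequence: 10 steps (1, 2, 3, 4, 5, 7, 8, 9, 10, 12) from isovanillin.

## Steps most likely to fail, with fallbacks

**Step 4 (alkylation of the Boc-sarcosinate enolate).** The enolate may self-condense or alkylate sluggishly. The fallback sets out from bromide 4 and comes back to the route at 7. Bromide 4 alkylates commercial methyl N-(diphenylmethylidene)glycinate under solid–liquid phase transfer (K2CO3, Bu4NBr, MeCN, 60 °C), a stabilised and very dependable glycine anion equivalent, to give methyl 3-[3-(benzyloxy)-4-methoxyphenyl]-2-[(diphenylmethylidene)amino]propanoate F1. Hydrolysis of the imine with 1 M HCl/THF and then NaHCO3 gives methyl 2-amino-3-[3-(benzyloxy)-4-methoxyphenyl]propanoate F2. Boc2O/Et3N in CH2Cl2 gives methyl 3-[3-(benzyloxy)-4-methoxyphenyl]-2-[(tert-butoxycarbonyl)amino]propanoate F3. N-Methylation of the carbamate with NaH/MeI in THF/DMF at 0 °C (racemisation is irrelevant) then delivers 7.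

**Step 7 (crossed Claisen condensation).** Two hindered partners and a moderately nucleophilic aryl-stabilised enolate may give low conversion. The fallback sets out from acid 8 and comes back at 15. Acid 8 is coupled with MeNHOMe·HCl (EDC·HCl, HOBt, iPr2NEt, CH2Cl2) to give the Weinreb amide tert-butyl N-{3-[3-(benzyloxy)-4-methoxyphenyl]-1-[methoxy(methyl)amino]-1-oxopropan-2-yl}-N-methylcarbamate F4. Commercial 4-MeOC6H4CH2MgCl in THF at 0 °C adds once through the stable chelate to give tert-butyl N-{1-[3-(benzyloxy)-4-methoxyphenyl]-4-(4-methoxyphenyl)-3-oxobutan-2-yl}-N-methylcarbamate F5. TFA/CH2Cl2 then removes the Boc group to give 15, so steps 6 to 8 are bypassed.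

**Step 9 (cyanamide condensation).** The hindered secondary amine may guanylate slowly while the amino ketone dimerises to a dihydropyrazine. The fallback sets out from 15 and comes back at 17. Amino ketone salt 15 is guanylated with the strongly electrophilic N,N'-di-Boc-N''-triflylguanidine and Et3N in CH2Cl2 at rt to give N,N'-bis(tert-butoxycarbonyl)-N''-{1-[3-(benzyloxy)-4-methoxyphenyl]-4-(4-methoxyphenyl)-3-oxobutan-2-yl}-N''-methylguanidine F6. TFA/CH2Cl2 removes both Boc groups to release ketoguanidine 16 as its salt, which is warmed in EtOH to cyclise and dehydrate, and a basic work-up gives 17.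

## Further compounds

F1 | step 4 | methyl 3-[3-(benzyloxy)-4-methoxyphenyl]-2-[(diphenylmethylidene)amino]propanoate (racemic) | COC(=O)C(Cc1ccc(OC)c(OCc2ccccc2)c1)N=C(c1ccccc1)c1ccccc1
F2 | step 4 | methyl 2-amino-3-[3-(benzyloxy)-4-methoxyphenyl]propanoate (racemic) | COC(=O)C(N)Cc1ccc(OC)c(OCc2ccccc2)c1
F3 | step 4 | methyl 3-[3-(benzyloxy)-4-methoxyphenyl]-2-[(tert-butoxycarbonyl)amino]propanoate (racemic) | COC(=O)C(Cc1ccc(OC)c(OCc2ccccc2)c1)NC(=O)OC(C)(C)C
F4 | step 7 | tert-butyl N-{3-[3-(benzyloxy)-4-methoxyphenyl]-1-[methoxy(methyl)amino]-1-oxopropan-2-yl}-N-methylcarbamate (racemic) | CON(C)C(=O)C(Cc1ccc(OC)c(OCc2ccccc2)c1)N(C)C(=O)OC(C)(C)C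
F5 | step 7 | tert-butyl N-{1-[3-(benzyloxy)-4-methoxyphenyl]-4-(4-methoxyphenyl)-3-oxobutan-2-yl}-N-methylcarbamate (racemic) | COc1ccc(CC(=O)C(Cc2ccc(OC)c(OCc3ccccc3)c2)N(C)C(=O)OC(C)(C)C)cc1
F6 | step 9 | N,N'-bis(tert-butoxycarbonyl)-N''-{1-[3-(benzyloxy)-4-methoxyphenyl]-4-(4-methoxyphenyl)-3-oxobutan-2-yl}-N''-methylguanidine (racemic) | CC(C)(C)OC(=O)NC(=NC(=O)OC(C)(C)C)N(C)C(Cc1ccc(OC)c(OCc2ccccc2)c1)C(=O)Cc1ccc(OC)cc1
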